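Camelliol C is divided at its central allylic CH2–CH2 bond into farnesyl phenyl sulfone and a C15 cyclohexenyl bromide. In the single ring (C3 carbinol, C4 gem-dimethyl, C5 carrying the chain, C10(Me)=C1, C2) the array O–C3–C4–C5–C10=C is a disguised γ,δ-unsaturated acid, so the plan rests on the C4–C5 bond. Ireland–Claisen rearrangement of an open-chain (S,E)-allylic isobutyrate, grown from geraniol, makes this bond, quaternary C4 and stereocentre C5 in one operation and parks an ethylidene on C10. Allylation at C3 and a propene-releasing metathesis then close the ring, discarding the carbinol carbon that steered C5.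

Key step: step 6

Assumption: commercial geraniol and (2E,6E)-farnesyl bromide are taken as geometrically pure. Ring atoms keep the numbers used above. PMB = 4-methoxybenzyl, Ipc = isopinocampheyl, MIB = 3-exo-morpholinoisoborneol, LDA = LiN(i-Pr)2.

Step 1
Reactants: 1 geraniol
Product: 2 (E)-geranyl 4-methoxybenzyl ether
Conditions: NaH, PMBCl, Bu4NI (cat.), THF/DMF, 0 °C → rt
Reagents that add atoms: 4-methoxybenzyl chloride, COc1ccc(CCl)cc1
Why: Williamson etherification of the sodium alkoxide with the benzylic chloride (iodide catalysis) should give an ether that tolerates every base, hydride and oxidant used before step 12.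

Step 2
Reactants: 2 (E)-geranyl 4-methoxybenzyl ether
Product: 3 (2E,6E)-8-(4-methoxybenzyloxy)-2,6-dimethylocta-2,6-dien-1-ol
Conditions: SeO2 (0.1 equiv), t-BuOOH (3 equiv), salicylic acid (0.1 equiv), CH2Cl2, 0 °C → rt
Reagents that add atoms: selenium dioxide, O=[Se]=O; tert-butyl hydroperoxide (terminal oxidant), CC(C)(C)OO
Why: Riley allylic oxidation (ene reaction, then [2,3]-shift of the allylseleninic acid) attacks the more electron-rich terminal alkene and hydroxylates only the methyl trans to the chain, which fixes the (E)-geometry needed in step 6, and any enal 4 already formed is simply carried into step 3.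

Step 3
Reactants: 3 (2E,6E)-8-(4-methoxybenzyloxy)-2,6-dimethylocta-2,6-dien-1-ol
Product: 4 (2E,6E)-8-(4-methoxybenzyloxy)-2,6-dimethylocta-2,6-dienal
Conditions: MnO2 (activated, excess), CH2Cl2, rt
Reagents that add atoms: none
Why: Heterogeneous MnO2 oxidation is specific for allylic alcohols, stops at the aldehyde and leaves the alkene geometry and the PMB ether untouched.

Step 4
Reactants: 4 (2E,6E)-8-(4-methoxybenzyloxy)-2,6-dimethylocta-2,6-dienal
Product: 5 (2S,3E,7E)-9-(4-methoxybenzyloxy)-3,7-dimethylnona-3,7-dien-2-ol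
Conditions: Me2Zn (2.5 equiv), (2S)-(−)-MIB (8 mol %), toluene/hexane, 0 °C → rt; aq. NH4Cl
Reagents that add atoms: dimethylzinc, C[Zn]C
Why: Noyori-type amino-alcohol-catalysed dialkylzinc addition, for which enals are good substrates, should deliver methyl to the Si face and set the (S)-carbinol in a single step, and the minor (R)-alcohol ends up as a separable diastereomer after step 9.

Step 5
Reactants: 5 (2S,3E,7E)-9-(4-methoxybenzyloxy)-3,7-dimethylnona-3,7-dien-2-ol; 6 isobutyryl chloride
Product: 7 (2S,3E,7E)-9-(4-methoxybenzyloxy)-3,7-dimethylnona-3,7-dien-2-yl 2-methylpropanoate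
Conditions: Et3N, DMAP (cat.), CH2Cl2, 0 °C → rt
Reagents that add atoms: none
Why: DMAP-catalysed O-acylation touches only the O–H bond, so the carbinol configuration is retained.

Step 6
Reactants: 7 (2S,3E,7E)-9-(4-methoxybenzyloxy)-3,7-dimethylnona-3,7-dien-2-yl 2-methylpropanoate
Product: 10 (3R,6E)-3-[(2E)-but-2-en-2-yl]-8-(4-methoxybenzyloxy)-2,2,6-trimethyloct-6-enoic acid, via silyl ketene acetal 8 (not isolated), via trimethylsilyl ester 9 (not isolated)
Conditions: LDA, THF, −78 °C; Me3SiCl, −78 °C → rt, then 65 °C; aq. NaOH/THF, rt, then citric acid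
Reagents that add atoms: chlorotrimethylsilane, C[Si](C)(C)Cl (its silyl group sits only in 8 and 9 and is gone in 10)
Why: LDA deprotonates the isobutyrate, Me3SiCl traps the enolate on oxygen as 8 (no geometric isomers, since the terminus carries two methyls), and on warming 8 undergoes a concerted suprafacial [3,3]-sigmatropic shift in which the allylic C–O bond breaks while C4–C5 forms, giving 9, which mild hydrolysis turns into 10. The closest known reaction type is the Ireland–Claisen rearrangement of a secondary allylic ester with 1,3-chirality transfer, whose Claisen relatives on 2-methylallylic carbinols are a classical source of (E)-trisubstituted alkenes. No ring is closed, because the six-membered array exists only in the transition state. C5 is the only new stereocentre and is controlled by the (S)-carbinol carbon: with its methyl pseudo-equatorial, the ketene acetal must bond to the alkene face from which the oxygen departs, which on the (E)-alkene gives (R)-C5 and the (E)-ethylidene, and chair and boat converge because C4 is not stereogenic. The selectivity needed is pseudo-equatorial over pseudo-axial placement of that methyl, since the pseudo-axial path pairs a (Z)-ethylidene with (S)-C5, and it is secured by the 1,3-diaxial clash with the silyloxy-bearing acetal carbon and by the pure (E)-geometry from step 2. The intramolecular nature of the shift is what allows a quaternary and a tertiary carbon to be joined.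

Step 7
Reactants: 10 (3R,6E)-3-[(2E)-but-2-en-2-yl]-8-(4-methoxybenzyloxy)-2,2,6-trimethyloct-6-enoic acid
Product: 11 (3R,6E)-3-[(2E)-but-2-en-2-yl]-8-(4-methoxybenzyloxy)-2,2,6-trimethyloct-6-en-1-ol
Conditions: LiAlH4, THF, 0 °C → reflux; Fieser work-up
Reagents that add atoms: none
Why: LiAlH4 reduces even α-quaternary carboxylic acids to primary alcohols, while isolated alkenes, the PMB ether and C5 are inert.

Step 8
Reactants: 11 (3R,6E)-3-[(2E)-but-2-en-2-yl]-8-(4-methoxybenzyloxy)-2,2,6-trimethyloct-6-en-1-ol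
Product: 12 (3R,6E)-3-[(2E)-but-2-en-2-yl]-8-(4-methoxybenzyloxy)-2,2,6-trimethyloct-6-enal
Conditions: Dess–Martin periodinane, NaHCO3, CH2Cl2, 0 °C → rt
Reagents that add atoms: none
Why: Dess–Martin oxidation works near neutrality on hindered primary alcohols, and the aldehyde has no α-hydrogen, so nothing can epimerise.

Step 9
Reactants: 12 (3R,6E)-3-[(2E)-but-2-en-2-yl]-8-(4-methoxybenzyloxy)-2,2,6-trimethyloct-6-enal; 13 allylmagnesium bromide
Product: 15 (4S,6R,9E)-6-[(2E)-but-2-en-2-yl]-11-(4-methoxybenzyloxy)-5,5,9-trimethylundeca-1,9-dien-4-ol, via B-allyldiisopinocampheylborane 14 (not isolated)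
Conditions: (−)-Ipc2BOMe, CH2=CHCH2MgBr, Et2O, 0 °C → rt; then 12, −78 °C; NaOH, H2O2, rt
Reagents that add atoms: (−)-B-methoxydiisopinocampheylborane, COB([C@@H]1C[C@@H]2C[C@H]([C@H]1C)C2(C)C)[C@@H]1C[C@@H]2C[C@H]([C@H]1C)C2(C)C (boron and Ipc groups sit only in 14)
Why: Brown allylboration with the reagent derived from (+)-α-pinene transfers allyl through a closed chair to the Si face of the aldehyde, the sense established for pivalaldehyde, so reagent control should set (S)-C3 whatever the bias of the remote C5 centre.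

Step 10
Reactants: 15 (4S,6R,9E)-6-[(2E)-but-2-en-2-yl]-11-(4-methoxybenzyloxy)-5,5,9-trimethylundeca-1,9-dien-4-ol
Product: 16 (1S,5R)-5-[(3E)-5-(4-methoxybenzyloxy)-3-methylpent-3-enyl]-4,6,6-trimethylcyclohex-3-en-1-ol
Conditions: second-generation Grubbs catalyst (H2IMes)(PCy3)Cl2Ru=CHPh (5–10 mol %), 1,4-benzoquinone (10 mol %), toluene (2 mM), 80 °C, argon sparge
Reagents that add atoms: none
Why: In this ring-closing metathesis the catalyst loads on the monosubstituted allyl terminus and the carbene closes a six-membered ring on the nearby ethylidene (helped by the gem-dimethyl group) with loss of propene, whereas the side-chain alkene could only give an eight-membered ring and no stereocentre is touched.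

Step 11
Reactants: 16 (1S,5R)-5-[(3E)-5-(4-methoxybenzyloxy)-3-methylpent-3-enyl]-4,6,6-trimethylcyclohex-3-en-1-ol
Product: 17 (1S,5R)-5-[(3E)-5-(4-methoxybenzyloxy)-3-methylpent-3-enyl]-4,6,6-trimethylcyclohex-3-enyl acetate
Conditions: Ac2O, Et3N, DMAP, CH2Cl2, rt
Reagents that add atoms: acetic anhydride, CC(=O)OC(C)=O
Why: DMAP-catalysed acetylation caps the equatorial C3 hydroxyl with a group that should survive steps 12 to 15 and is removed by the hydride of step 16, which saves a separate deprotection.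

Step 12
Reactants: 17 (1S,5R)-5-[(3E)-5-(4-methoxybenzyloxy)-3-methylpent-3-enyl]-4,6,6-trimethylcyclohex-3-enyl acetate
Product: 18 (1S,5R)-5-[(3E)-5-hydroxy-3-methylpent-3-enyl]-4,6,6-trimethylcyclohex-3-enyl acetate
Conditions: DDQ (1.2 equiv), CH2Cl2/pH 7 buffer, 0 °C
Reagents that add atoms: none
Why: Oxidative PMB cleavage proceeds by hydride abstraction to the stabilised 4-methoxybenzyl oxocarbenium ion and hydrolysis, and the acetate and unactivated trisubstituted alkenes do not react with a small excess of DDQ at 0 °C.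

Step 13
Reactants: 18 (1S,5R)-5-[(3E)-5-hydroxy-3-methylpent-3-enyl]-4,6,6-trimethylcyclohex-3-enyl acetate
Product: 20 (1S,5R)-5-[(3E)-5-bromo-3-methylpent-3-enyl]-4,6,6-trimethylcyclohex-3-enyl acetate, via allylic mesylate 19 (not isolated)
Conditions: MsCl, Et3N, THF, −40 °C; LiBr, THF, −40 → 0 °C; used without storage
Reagents that add atoms: lithium bromide, [Li+].[Br-]; methanesulfonyl chloride, CS(=O)(=O)Cl (its mesyl group sits only in 19)
Why: Mesylation followed by in situ SN2 displacement with bromide is non-acidic, so the (E)-alkene is kept and allylic transposition is avoided.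

Step 14
Reactants: 21 (2E,6E)-farnesyl bromide
Product: 22 (2E,6E)-farnesyl phenyl sulfone
Conditions: PhSO2Na, DMF, rt
Reagents that add atoms: sodium benzenesulfinate, [Na+].[O-]S(=O)c1ccccc1
Why: The soft sulfur of the sulfinate displaces the primary allylic bromide by SN2 without transposition or loss of alkene geometry.

Step 15
Reactants: 20 (1S,5R)-5-[(3E)-5-bromo-3-methylpent-3-enyl]-4,6,6-trimethylcyclohex-3-enyl acetate; 22 (2E,6E)-farnesyl phenyl sulfone
Product: 24 C30 sulfone acetate (farnesyl C1 bearing PhSO2 bonded to the former CH2Br carbon of 20; epimers at the sulfonyl carbon; ring 1S,5R), via lithiated sulfone 23 (not isolated)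
Conditions: 22 (1.2 equiv), n-BuLi, THF, −78 °C; then 20, −78 → −40 °C; cold aq. NH4Cl quench
Reagents that add atoms: n-butyllithium, [Li]CCCC (lithium sits only in 23)
Why: Biellmann-type alkylation of the α-lithiated allylic sulfone occurs at its α-carbon by SN2 on the allylic bromide far faster than attack on the acetate at −78 °C, and the new sulfonyl-bearing centre is erased in step 16.

Step 16
Reactants: 24 C30 sulfone acetate
Product: 26 camelliol C, via hydroxy sulfone 25 (not isolated)
Conditions: LiEt3BH (6 equiv), Pd(dppp)Cl2 (5 mol %), THF, 0 °C → rt; aq. NH4Cl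
Reagents that add atoms: none
Why: LiEt3BH reduces the acetate to the alkoxide of 25 and the divalent palladium precatalyst to zerovalent palladium, which ionises the allylic sulfone to a π-allyl complex that accepts hydride at its less substituted terminus, so this palladium-catalysed reductive desulfonylation should leave the (E)-trisubstituted alkene in place.

Compound list
1 | geraniol | CC(C)=CCC/C(C)=C/CO | starting material
2 | (E)-geranyl 4-methoxybenzyl ether | CC(C)=CCC/C(C)=C/COCc1ccc(OC)cc1 | intermediate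
3 | (2E,6E)-8-(4-methoxybenzyloxy)-2,6-dimethylocta-2,6-dien-1-ol | OC/C(C)=C/CC/C(C)=C/COCc1ccc(OC)cc1 | intermediate
4 | (2E,6E)-8-(4-methoxybenzyloxy)-2,6-dimethylocta-2,6-dienal | O=C/C(C)=C/CC/C(C)=C/COCc1ccc(OC)cc1 | intermediate
5 | (2S,3E,7E)-9-(4-methoxybenzyloxy)-3,7-dimethylnona-3,7-dien-2-ol | C[C@H](O)/C(C)=C/CC/C(C)=C/COCc1ccc(OC)cc1 | intermediate
6 | isobutyryl chloride | CC(C)C(=O)Cl | starting material
7 | (2S,3E,7E)-9-(4-methoxybenzyloxy)-3,7-dimethylnona-3,7-dien-2-yl 2-methylpropanoate | C[C@H](OC(=O)C(C)C)/C(C)=C/CC/C(C)=C/COCc1ccc(OC)cc1 | intermediate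
8 | trimethylsilyl ketene acetal of 7 (formed in the flask) | C[C@H](OC(O[Si](C)(C)C)=C(C)C)/C(C)=C/CC/C(C)=C/COCc1ccc(OC)cc1 | intermediate
9 | trimethylsilyl ester of 10 (formed in the flask) | C[Si](C)(C)OC(=O)C(C)(C)[C@H](CC/C(C)=C/COCc1ccc(OC)cc1)/C(C)=C/C | intermediate
10 | (3R,6E)-3-[(2E)-but-2-en-2-yl]-8-(4-methoxybenzyloxy)-2,2,6-trimethyloct-6-enoic acid | OC(=O)C(C)(C)[C@H](CC/C(C)=C/COCc1ccc(OC)cc1)/C(C)=C/C | intermediate
11 | (3R,6E)-3-[(2E)-but-2-en-2-yl]-8-(4-methoxybenzyloxy)-2,2,6-trimethyloct-6-en-1-ol | OCC(C)(C)[C@H](CC/C(C)=C/COCc1ccc(OC)cc1)/C(C)=C/C | intermediate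
12 | (3R,6E)-3-[(2E)-but-2-en-2-yl]-8-(4-methoxybenzyloxy)-2,2,6-trimethyloct-6-enal | O=CC(C)(C)[C@H](CC/C(C)=C/COCc1ccc(OC)cc1)/C(C)=C/C | intermediate
13 | allylmagnesium bromide | C=CC[Mg]Br | starting material
14 | (−)-B-allyldiisopinocampheylborane, Ipc groups from (+)-α-pinene (formed in the flask) | C=CCB([C@@H]1C[C@@H]2C[C@H]([C@H]1C)C2(C)C)[C@@H]1C[C@@H]2C[C@H]([C@H]1C)C2(C)C | intermediate
15 | (4S,6R,9E)-6-[(2E)-but-2-en-2-yl]-11-(4-methoxybenzyloxy)-5,5,9-trimethylundeca-1,9-dien-4-ol | C=CC[C@H](O)C(C)(C)[C@H](CC/C(C)=C/COCc1ccc(OC)cc1)/C(C)=C/C | intermediate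
16 | (1S,5R)-5-[(3E)-5-(4-methoxybenzyloxy)-3-methylpent-3-enyl]-4,6,6-trimethylcyclohex-3-en-1-ol | COc1ccc(COC/C=C(\C)CC[C@@H]2C(C)=CC[C@H](O)C2(C)C)cc1 | intermediate
17 | acetate of 16 | COc1ccc(COC/C=C(\C)CC[C@@H]2C(C)=CC[C@H](OC(C)=O)C2(C)C)cc1 | intermediate
18 | (1S,5R)-5-[(3E)-5-hydroxy-3-methylpent-3-enyl]-4,6,6-trimethylcyclohex-3-enyl acetate | OC/C=C(\C)CC[C@@H]1C(C)=CC[C@H](OC(C)=O)C1(C)C | intermediate
19 | primary allylic mesylate of 18 (formed in the flask) | CS(=O)(=O)OC/C=C(\C)CC[C@@H]1C(C)=CC[C@H](OC(C)=O)C1(C)C | intermediate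
20 | (1S,5R)-5-[(3E)-5-bromo-3-methylpent-3-enyl]-4,6,6-trimethylcyclohex-3-enyl acetate | BrC/C=C(\C)CC[C@@H]1C(C)=CC[C@H](OC(C)=O)C1(C)C | intermediate
21 | (2E,6E)-farnesyl bromide | CC(C)=CCC/C(C)=C/CC/C(C)=C/CBr | starting material
22 | (2E,6E)-farnesyl phenyl sulfone | CC(C)=CCC/C(C)=C/CC/C(C)=C/CS(=O)(=O)c1ccccc1 | intermediate
23 | α-lithiated 22 (formed in the flask) | CC(C)=CCC/C(C)=C/CC/C(C)=C/C([Li])S(=O)(=O)c1ccccc1 | intermediate
24 | C30 sulfone acetate, epimers at the sulfonyl carbon | CC(C)=CCC/C(C)=C/CC/C(C)=C/C(S(=O)(=O)c1ccccc1)C/C=C(\C)CC[C@@H]2C(C)=CC[C@H](OC(C)=O)C2(C)C | intermediate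
25 | C30 hydroxy sulfone, present as its lithium alkoxide (formed in the flask) | CC(C)=CCC/C(C)=C/CC/C(C)=C/C(S(=O)(=O)c1ccccc1)C/C=C(\C)CC[C@@H]2C(C)=CC[C@H](O)C2(C)C | intermediate
26 | camelliol C, (3S,5R) | CC(C)=CCC/C(C)=C/CC/C(C)=C/CC/C=C(\C)CC[C@@H]1C(C)=CC[C@H](O)C1(C)C | target

Total step count: 16. Longest linear sequence: 15 steps (steps 1–13, 15 and 16, from 1 to 26). Step 14 is the only side branch.

Steps most likely to fail

Step 10, ring closure. The carbene formed at the allyl terminus may engage the crowded ethylidene too slowly. Intermolecular dimerisation at the terminal alkene, or migration of that alkene caused by ruthenium hydrides, could then take over.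
- The fallback keeps the C4–C5 rearrangement but gives the metathesis a lighter partner. It sets out from 3 and returns at 16.
- Alcohol 3 is acylated with 6 to the primary allylic isobutyrate F1.
- LDA and Me3SiCl give the silyl ketene acetal F2, which rearranges to the silyl ester F3 and, after hydrolysis, to the racemic isopropenyl acid F4.
- LiAlH4 gives the racemic neopentyl alcohol F5, and Dess–Martin periodinane gives the racemic aldehyde F6.
- Allylboration with 14 converts the two enantiomers into the (4S,6R)-triene alcohol F7 and the (4S,6S)-triene alcohol F8. These are diastereomers and are parted by chromatography.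
- F7 then closes with the same catalyst on a 1,1-disubstituted alkene, the standard case for trisubstituted cyclohexenes, and loses ethene to give 16.
- The price is that C5 is no longer steered, so the 5S half of the material is discarded.

Step 6, rearrangement. Three processes could hurt this step:
- fragmentation or C-silylation of the hindered enolate before O-silylation;
- sluggish bond formation between two congested carbons;
- leakage through the pseudo-axial transition state, which erodes C5.

The fallback moves construction of the quaternary centre to after the [3,3] event. It sets out from 5 and returns at 11.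
- Heating 5 with triethyl orthoacetate and catalytic propionic acid at 135 °C (Johnson–Claisen) gives the mixed orthoester F9.
- F9 loses ethanol to the ketene acetal F10, whose unsubstituted terminus bonds to C5 with the same chirality transfer and gives the ethyl ester F11.
- LDA and MeI give the monomethyl ester F12. A second enolisation (LDA, DMPU) and MeI give the gem-dimethyl ester F13.
- LiAlH4 reduces F13 to 11.

Step 9, allylboration. Facial selectivity may erode if the bulky α-quaternary aldehyde and its C5 centre oppose the reagent. The fallback gives up acyclic control and sets C3 on the ring. It sets out from 12 and returns at 16.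
- Plain addition of 13 to 12 (Et2O, −78 °C) gives 15 together with the (4R,6R)-epimeric alcohol F14.
- Metathesis of the mixture as in step 10 gives 16 and the (1R,5R)-cyclohexenol F15.
- Buffered Dess–Martin oxidation converges both on the cyclohexenone F16.
- NaBH4 in MeOH/CH2Cl2 at −40 °C should add hydride axially, on the face away from the axial C4 methyl. This gives the equatorial alcohol cis to the C5 chain, which is 16.

Further compounds
F1 | step 10 | (2E,6E)-8-(4-methoxybenzyloxy)-2,6-dimethylocta-2,6-dienyl 2-methylpropanoate | CC(C)C(=O)OC/C(C)=C/CC/C(C)=C/COCc1ccc(OC)cc1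
F2 | step 10 | trimethylsilyl ketene acetal of F1 | CC(C)=C(O[Si](C)(C)C)OC/C(C)=C/CC/C(C)=C/COCc1ccc(OC)cc1
F3 | step 10 | trimethylsilyl ester of F4, racemic | C[Si](C)(C)OC(=O)C(C)(C)C(CC/C(C)=C/COCc1ccc(OC)cc1)C(C)=C
F4 | step 10 | racemic (6E)-8-(4-methoxybenzyloxy)-2,2,6-trimethyl-3-(prop-1-en-2-yl)oct-6-enoic acid | OC(=O)C(C)(C)C(CC/C(C)=C/COCc1ccc(OC)cc1)C(C)=C
F5 | step 10 | racemic (6E)-8-(4-methoxybenzyloxy)-2,2,6-trimethyl-3-(prop-1-en-2-yl)oct-6-en-1-ol | OCC(C)(C)C(CC/C(C)=C/COCc1ccc(OC)cc1)C(C)=C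
F6 | step 10 | racemic (6E)-8-(4-methoxybenzyloxy)-2,2,6-trimethyl-3-(prop-1-en-2-yl)oct-6-enal | O=CC(C)(C)C(CC/C(C)=C/COCc1ccc(OC)cc1)C(C)=C
F7 | step 10 | (4S,6R,9E)-11-(4-methoxybenzyloxy)-5,5,9-trimethyl-6-(prop-1-en-2-yl)undeca-1,9-dien-4-ol | C=CC[C@H](O)C(C)(C)[C@H](CC/C(C)=C/COCc1ccc(OC)cc1)C(C)=C
F8 | step 10 | (4S,6S,9E)-11-(4-methoxybenzyloxy)-5,5,9-trimethyl-6-(prop-1-en-2-yl)undeca-1,9-dien-4-ol | C=CC[C@H](O)C(C)(C)[C@@H](CC/C(C)=C/COCc1ccc(OC)cc1)C(C)=C
F9 | step 6 | mixed diethyl orthoacetate of 5 | C[C@H](OC(C)(OCC)OCC)/C(C)=C/CC/C(C)=C/COCc1ccc(OC)cc1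
F10 | step 6 | ethyl ketene acetal of 5 | C[C@H](OC(=C)OCC)/C(C)=C/CC/C(C)=C/COCc1ccc(OC)cc1
F11 | step 6 | ethyl (3S,6E)-3-[(2E)-but-2-en-2-yl]-8-(4-methoxybenzyloxy)-6-methyloct-6-enoate | CCOC(=O)C[C@H](CC/C(C)=C/COCc1ccc(OC)cc1)/C(C)=C/C
F12 | step 6 | ethyl (3S,6E)-3-[(2E)-but-2-en-2-yl]-8-(4-methoxybenzyloxy)-2,6-dimethyloct-6-enoate, epimers at C2 | CCOC(=O)C(C)[C@H](CC/C(C)=C/COCc1ccc(OC)cc1)/C(C)=C/C
F13 | step 6 | ethyl (3R,6E)-3-[(2E)-but-2-en-2-yl]-8-(4-methoxybenzyloxy)-2,2,6-trimethyloct-6-enoate | CCOC(=O)C(C)(C)[C@H](CC/C(C)=C/COCc1ccc(OC)cc1)/C(C)=C/C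
F14 | step 9 | (4R,6R,9E)-6-[(2E)-but-2-en-2-yl]-11-(4-methoxybenzyloxy)-5,5,9-trimethylundeca-1,9-dien-4-ol | C=CC[C@@H](O)C(C)(C)[C@H](CC/C(C)=C/COCc1ccc(OC)cc1)/C(C)=C/C
F15 | step 9 | (1R,5R)-5-[(3E)-5-(4-methoxybenzyloxy)-3-methylpent-3-enyl]-4,6,6-trimethylcyclohex-3-en-1-ol | COc1ccc(COC/C=C(\C)CC[C@@H]2C(C)=CC[C@@H](O)C2(C)C)cc1
F16 | step 9 | (5R)-5-[(3E)-5-(4-methoxybenzyloxy)-3-methylpent-3-enyl]-4,6,6-trimethylcyclohex-3-en-1-one | COc1ccc(COC/C=C(\C)CC[C@@H]2C(C)=CCC(=O)C2(C)C)cc1
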